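## Retrosynthetic overview

- Numbering: ring A is the 3,4,5-trimethoxyphenyl ring, ring B the guaiacyl ring with the 3-hydroxypropyl chain; C7 is the carbinol carbon on ring A, C8 the ether-bearing carbon, C9 the methyl carbon.
- The strategy rests on C8, which is bonded at once to the phenolic oxygen of ring B and to carbinol carbon C7. C8 is therefore traced to the carbene carbon of ethyl diazoacetate 4, which takes up phenol 3 (C8–O bond) and aldehyde 5 (C7–C8 bond) in one operation.
- The C9 methyl group is carried through the key step as the ethyl ester of 7 and is unmasked afterwards: ester reduction, primary tosylation, hydride displacement, desilylation.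
- Phenol 3 comes from dihydroconiferyl alcohol 1 by bis-silylation and selective aryl desilylation; the primary alcohol must be masked because it would capture the carbene ahead of the phenol.
- No ring is formed at any stage: rings A and B are bought intact.

Key step: step 3

Assumption: the sense of induction of a BINOL-derived phosphoric acid in this untested trapping cannot be assigned in advance; the (R)-acid is written, and its (S)-enantiomer is to be used if that one proves to favour the (2S,3S) ester.

Remark: the C8 descriptor changes from S in ester 7 to R in 8–11 only because the CIP ranking of the C9 substituent changes; the configuration is the same throughout.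

## Route

Step 1
Reactants: 1 dihydroconiferyl alcohol [4-(3-hydroxypropyl)-2-methoxyphenol]
Product: 2 tert-butyl{3-[4-(tert-butyldimethylsilyloxy)-3-methoxyphenyl]propoxy}dimethylsilane
Conditions: TBSCl (2.4 equiv), imidazole (5 equiv), DMF, 0 °C to rt
Reagents that add atoms: tert-butyldimethylsilyl chloride, CC(C)(C)[Si](C)(C)Cl
Why: Imidazole-promoted silyl ether formation caps both the primary alcohol and the phenol, which is more dependable than trying to silylate the aliphatic hydroxyl alone; no stereocentre is involved.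

Step 2
Reactants: 2 tert-butyl{3-[4-(tert-butyldimethylsilyloxy)-3-methoxyphenyl]propoxy}dimethylsilane
Product: 3 4-[3-(tert-butyldimethylsilyloxy)propyl]-2-methoxyphenol
Conditions: K2CO3 (1.5 equiv), MeOH, rt; aq. NH4Cl
Reagents that add atoms: none
Why: Base-mediated methanolysis (chemoselective desilylation) cleaves the aryl silyl ether much faster than the alkyl one because phenoxide is the better leaving group, so only the phenol is freed.

Step 3
Reactants: 3 4-[3-(tert-butyldimethylsilyloxy)propyl]-2-methoxyphenol; 4 ethyl diazoacetate; 5 3,4,5-trimethoxybenzaldehyde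
Product: 7 ethyl (2S,3S)-2-{4-[3-(tert-butyldimethylsilyloxy)propyl]-2-methoxyphenoxy}-3-hydroxy-3-(3,4,5-trimethoxyphenyl)propanoate, via enol 6 (not isolated)
Conditions: Rh2(OAc)4 (2 mol %), (R)-3,3'-bis(2,4,6-triisopropylphenyl)-1,1'-binaphthyl-2,2'-diyl hydrogen phosphate (10 mol %), 4 Å MS, CH2Cl2, −20 °C; 5 (2 equiv) present from the start, 4 (1.3 equiv) added over 6 h by syringe pump
Reagents that add atoms: ethyl diazoacetate (4), CCOC(=O)C=[N+]=[N-]; 3,4,5-trimethoxybenzaldehyde (5), COc1cc(C=O)cc(OC)c1OC
Why: Proposed new method: Rh2(OAc)4 turns 4 into an electrophilic, catalyst-bound carbene, the phenolic oxygen of 3 adds to it, and the rhodium-bound oxonium ylide leaves the metal as the (E)-enol 6, which the phosphoric acid holds through P=O···H–O(enol) while its P–OH activates aldehyde 5, so that C7–C8 bond formation can outrun the 1,2-proton shift that would end in plain O–H insertion. The closest known reaction type is the Rh2(OAc)4/Brønsted acid co-catalysed three-component coupling of diazo esters, alcohols and imines or aldehydes (Mannich- or aldol-type trapping of protic oxonium ylides); new here is the union of a phenol, an acceptor-only diazoacetate and an electron-rich aryl aldehyde under enantio- and erythro-control. No ring is closed; the step forms the C8–O(ring B) and C7–C8 bonds. Both new stereocentres, C8 (ester C2) and C7 (ester C3), are set in the single C–C bond-forming event inside the chiral pocket of the acid, whose 3,3'-aryl groups must select the enol face, the aldehyde face and their anti (erythro) approach, since neither substrate carries a stereocentre. Chemoselectivity is secured by the substrate design: the only free O–H is the phenol, the para position of ring B is blocked against C–H attack, aldehyde 5 cannot enolise, and slow addition of 4 at low temperature over molecular sieves suppresses carbene dimerisation, carbonyl-ylide (dioxolane) formation and water insertion.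

Step 4
Reactants: 7 ethyl (2S,3S)-2-{4-[3-(tert-butyldimethylsilyloxy)propyl]-2-methoxyphenoxy}-3-hydroxy-3-(3,4,5-trimethoxyphenyl)propanoate
Product: 8 (1S,2R)-2-{4-[3-(tert-butyldimethylsilyloxy)propyl]-2-methoxyphenoxy}-1-(3,4,5-trimethoxyphenyl)propane-1,3-diol
Conditions: LiBH4 (2 equiv), THF, 0 °C to rt; aq. NH4Cl
Reagents that add atoms: none
Why: Chemoselective hydride reduction of the ester to the primary alcohol, at low temperature and weak basicity so that retro-aldol cleavage and C8 epimerisation should not compete; neither stereocentre is touched and the silyl and aryl ethers are inert.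

Step 5
Reactants: 8 (1S,2R)-2-{4-[3-(tert-butyldimethylsilyloxy)propyl]-2-methoxyphenoxy}-1-(3,4,5-trimethoxyphenyl)propane-1,3-diol
Product: 9 (2R,3S)-2-{4-[3-(tert-butyldimethylsilyloxy)propyl]-2-methoxyphenoxy}-3-hydroxy-3-(3,4,5-trimethoxyphenyl)propyl 4-methylbenzenesulfonate
Conditions: TsCl (1.1 equiv), pyridine, CH2Cl2, 0 °C
Reagents that add atoms: 4-toluenesulfonyl chloride, Cc1ccc(cc1)S(=O)(=O)Cl
Why: Selective sulfonylation (tosylation) should take the unhindered primary C9 hydroxyl ahead of the secondary benzylic C7 hydroxyl, which is flanked by ring A and the aryloxy group; no stereocentre is involved.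

Step 6
Reactants: 9 (2R,3S)-2-{4-[3-(tert-butyldimethylsilyloxy)propyl]-2-methoxyphenoxy}-3-hydroxy-3-(3,4,5-trimethoxyphenyl)propyl 4-methylbenzenesulfonate
Product: 10 (1S,2R)-2-{4-[3-(tert-butyldimethylsilyloxy)propyl]-2-methoxyphenoxy}-1-(3,4,5-trimethoxyphenyl)propan-1-ol
Conditions: LiEt3BH (3 equiv), THF, 0 °C to rt; aq. NH4Cl
Reagents that add atoms: none
Why: SN2 hydride displacement of the primary sulfonate (Super-Hydride reduction) converts C9 into the methyl group after the first equivalent has deprotonated the C7 hydroxyl; C7 and C8 take no part, so their configuration is retained.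

Step 7
Reactants: 10 (1S,2R)-2-{4-[3-(tert-butyldimethylsilyloxy)propyl]-2-methoxyphenoxy}-1-(3,4,5-trimethoxyphenyl)propan-1-ol
Product: 11 (1S,2R)-2-[4-(3-hydroxypropyl)-2-methoxyphenoxy]-1-(3,4,5-trimethoxyphenyl)propan-1-ol (target)
Conditions: Bu4NF (1.5 equiv), THF, 0 °C to rt; water
Reagents that add atoms: none
Why: Fluoride-mediated desilylation, driven by Si–F bond formation, frees the primary alcohol under non-acidic conditions, so the benzylic C7 carbinol cannot ionise and both stereocentres stay intact.

## Compound list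

1 | dihydroconiferyl alcohol, 4-(3-hydroxypropyl)-2-methoxyphenol | COc1cc(CCCO)ccc1O | starting material
2 | tert-butyl{3-[4-(tert-butyldimethylsilyloxy)-3-methoxyphenyl]propoxy}dimethylsilane | COc1cc(CCCO[Si](C)(C)C(C)(C)C)ccc1O[Si](C)(C)C(C)(C)C | intermediate
3 | 4-[3-(tert-butyldimethylsilyloxy)propyl]-2-methoxyphenol | COc1cc(CCCO[Si](C)(C)C(C)(C)C)ccc1O | intermediate
4 | ethyl diazoacetate | CCOC(=O)C=[N+]=[N-] | starting material
5 | 3,4,5-trimethoxybenzaldehyde | COc1cc(C=O)cc(OC)c1OC | starting material
6 | (E)-2-{4-[3-(tert-butyldimethylsilyloxy)propyl]-2-methoxyphenoxy}-1-ethoxyethen-1-ol (enol, aryloxy cis to the enol hydroxyl) | COc1cc(CCCO[Si](C)(C)C(C)(C)C)ccc1O/C=C(\O)OCC | intermediate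
7 | ethyl (2S,3S)-2-{4-[3-(tert-butyldimethylsilyloxy)propyl]-2-methoxyphenoxy}-3-hydroxy-3-(3,4,5-trimethoxyphenyl)propanoate | COc1cc(CCCO[Si](C)(C)C(C)(C)C)ccc1O[C@H](C(=O)OCC)[C@@H](O)c1cc(OC)c(OC)c(OC)c1 | intermediate
8 | (1S,2R)-2-{4-[3-(tert-butyldimethylsilyloxy)propyl]-2-methoxyphenoxy}-1-(3,4,5-trimethoxyphenyl)propane-1,3-diol | COc1cc(CCCO[Si](C)(C)C(C)(C)C)ccc1O[C@H](CO)[C@@H](O)c1cc(OC)c(OC)c(OC)c1 | intermediate
9 | (2R,3S)-2-{4-[3-(tert-butyldimethylsilyloxy)propyl]-2-methoxyphenoxy}-3-hydroxy-3-(3,4,5-trimethoxyphenyl)propyl 4-methylbenzenesulfonate | COc1cc(CCCO[Si](C)(C)C(C)(C)C)ccc1O[C@H](COS(=O)(=O)c1ccc(C)cc1)[C@@H](O)c1cc(OC)c(OC)c(OC)c1 | intermediate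
10 | (1S,2R)-2-{4-[3-(tert-butyldimethylsilyloxy)propyl]-2-methoxyphenoxy}-1-(3,4,5-trimethoxyphenyl)propan-1-ol | COc1cc(CCCO[Si](C)(C)C(C)(C)C)ccc1O[C@H](C)[C@@H](O)c1cc(OC)c(OC)c(OC)c1 | intermediate
11 | (1S,2R)-2-[4-(3-hydroxypropyl)-2-methoxyphenoxy]-1-(3,4,5-trimethoxyphenyl)propan-1-ol | COc1cc(CCCO)ccc1O[C@H](C)[C@@H](O)c1cc(OC)c(OC)c(OC)c1 | target

## Step count and risks

Total step count: 7. Longest linear sequence: 7 steps (1 to 11; 4 and 5 enter at step 3).

Steps most likely to fail:

1. Step 3 (proposed new method). The 1,2-proton shift of the enol may outrun capture by the only moderately electrophilic aldehyde, ending in simple O–H insertion. Alternatively the acid may fail to impose the anti (erythro) relation or the (2S,3S) sense. The fallback uses known chemistry with chiral-pool control and sets out from phenol 3. Mitsunobu etherification with ethyl (S)-lactate (PPh3, DIAD, THF, 0 °C) forms the C8–O bond with inversion and gives ethyl (2R)-2-{4-[3-(tert-butyldimethylsilyloxy)propyl]-2-methoxyphenoxy}propanoate F1. Treatment with MeNHOMe·HCl and iPrMgCl (THF, −20 °C) gives the Weinreb amide (2R)-2-{4-[3-(tert-butyldimethylsilyloxy)propyl]-2-methoxyphenoxy}-N-methoxy-N-methylpropanamide F2. Addition of 3,4,5-trimethoxyphenylmagnesium bromide (THF, −20 °C) gives (2R)-2-{4-[3-(tert-butyldimethylsilyloxy)propyl]-2-methoxyphenoxy}-1-(3,4,5-trimethoxyphenyl)propan-1-one F3. Chelation-controlled reduction with Zn(BH4)2 (Et2O, −30 °C) should then deliver hydride to the carbonyl face on the side of the C8 hydrogen, with zinc bridging the carbonyl and aryloxy oxygens, and give the erythro (1S,2R) alcohol. This is compound 10, where the route is rejoined with only step 7 left.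

2. Step 6. Once the C7 hydroxyl is deprotonated, alkoxide-triggered Grob-type fragmentation (to aldehyde 5 and an aryl vinyl ether) or 4-exo closure to an oxetane may compete with hydride delivery to C9. The fallback sets out from tosylate 9 and removes the alkoxide. Silylation (Et3SiOTf, 2,6-lutidine, CH2Cl2, −78 °C) gives (2R,3S)-2-{4-[3-(tert-butyldimethylsilyloxy)propyl]-2-methoxyphenoxy}-3-(triethylsilyloxy)-3-(3,4,5-trimethoxyphenyl)propyl 4-methylbenzenesulfonate F5. LiEt3BH (THF, 0 °C) then gives {(1S,2R)-2-{4-[3-(tert-butyldimethylsilyloxy)propyl]-2-methoxyphenoxy}-1-(3,4,5-trimethoxyphenyl)propoxy}triethylsilane F6. Excess Bu4NF (THF, rt) removes both silyl groups, so the route is rejoined at target 11.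

3. Step 5. Site discrimination may be poor, with sulfonylation also at the benzylic C7 hydroxyl or premature displacement of the tosylate in the flask. The fallback sets out from diol 8 and uses phosphonium activation, which is inherently selective for the primary position. PPh3, I2 and imidazole (THF, 0 °C) give (1S,2S)-2-{4-[3-(tert-butyldimethylsilyloxy)propyl]-2-methoxyphenoxy}-3-iodo-1-(3,4,5-trimethoxyphenyl)propan-1-ol F4. LiEt3BH (THF, −20 °C) reduces this iodide at a lower temperature than the sulfonate needs, and the route is rejoined at compound 10.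

## Further compounds

F1 | step 3 | ethyl (2R)-2-{4-[3-(tert-butyldimethylsilyloxy)propyl]-2-methoxyphenoxy}propanoate | COc1cc(CCCO[Si](C)(C)C(C)(C)C)ccc1O[C@H](C)C(=O)OCC
F2 | step 3 | (2R)-2-{4-[3-(tert-butyldimethylsilyloxy)propyl]-2-methoxyphenoxy}-N-methoxy-N-methylpropanamide | COc1cc(CCCO[Si](C)(C)C(C)(C)C)ccc1O[C@H](C)C(=O)N(C)OC
F3 | step 3 | (2R)-2-{4-[3-(tert-butyldimethylsilyloxy)propyl]-2-methoxyphenoxy}-1-(3,4,5-trimethoxyphenyl)propan-1-one | COc1cc(CCCO[Si](C)(C)C(C)(C)C)ccc1O[C@H](C)C(=O)c1cc(OC)c(OC)c(OC)c1
F4 | step 5 | (1S,2S)-2-{4-[3-(tert-butyldimethylsilyloxy)propyl]-2-methoxyphenoxy}-3-iodo-1-(3,4,5-trimethoxyphenyl)propan-1-ol | COc1cc(CCCO[Si](C)(C)C(C)(C)C)ccc1O[C@H](CI)[C@@H](O)c1cc(OC)c(OC)c(OC)c1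
F5 | step 6 | (2R,3S)-2-{4-[3-(tert-butyldimethylsilyloxy)propyl]-2-methoxyphenoxy}-3-(triethylsilyloxy)-3-(3,4,5-trimethoxyphenyl)propyl 4-methylbenzenesulfonate | COc1cc(CCCO[Si](C)(C)C(C)(C)C)ccc1O[C@H](COS(=O)(=O)c1ccc(C)cc1)[C@@H](O[Si](CC)(CC)CC)c1cc(OC)c(OC)c(OC)c1
F6 | step 6 | {(1S,2R)-2-{4-[3-(tert-butyldimethylsilyloxy)propyl]-2-methoxyphenoxy}-1-(3,4,5-trimethoxyphenyl)propoxy}triethylsilane | COc1cc(CCCO[Si](C)(C)C(C)(C)C)ccc1O[C@H](C)[C@@H](O[Si](CC)(CC)CC)c1cc(OC)c(OC)c(OC)c1
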